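The number 0.220, the rate constant of step 1 over that of step 2, is the target plateau: the share of the free partner at which substrate uses target up as fast as substrate and partner make it, with the way back of step 1 set aside. Substrate cancels from this balance, which is the quasi-steady state of target.

| flask | substrate | partner | scavenger | time |
|---|---|---|---|---|
| dawn | 1.0 mM | 1.10 mM | 1.00 mM | 1.0 min |
| dusk | 1.0 mM | 1.10 mM | 1.00 mM | 2.0 min |
| midnight | 1.0 mM | 1.10 mM | 1.00 mM | 4.0 min |

    substrate + partner ⇌ target + released group (K1 = 6.2, k1 = 9.0 /M/s)
    substrate + target → side product A (k2 = 41 /M/s)
    partner + released group ⇌ idle adduct, settled at all times (K3 = 1200 /M)
    scavenger + released group → scavenged by-product (k4 = 140 /M/s)
    substrate + released group → side product B (k5 = 14 /M/s)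

- in percentages every species weighs as the substrate in it: one side product A counts as two
- for released group the idle adduct is counted in
- run time (dawn): 1.0 min

- which of these there is most of at the end, counted by the substrate in it, dawn (side product B / target / side product A / substrate)
- which of these there is most of at the end, counted by the substrate in it, dusk (side product B / target / side product A / substrate)
- which of these there is most of at the end, counted by the substrate in it, midnight (side product B / target / side product A / substrate)
- final amount of the leader among these, as a percentage of the substrate charged, in dawn
- final amount of the leader among these, as a percentage of the substrate charged, in dusk
- final amount of the leader among these, as a percentage of the substrate charged, in midnight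

Dawn and dusk hold the same charges and differ in the time of reading, so the question is what the longer wait does. A substrate molecule has a fork: it meets partner and becomes target, or it meets target and is lost with it into side product A. Side product B is set aside in this reckoning because released group meets scavenger more often than substrate at the charge, by 10.0 to one.

Target climbs towards its plateau in about 0.407 min, its lifetime against substrate at the charge. After that, every passage through step 1 is paired with one through step 2, so two substrate molecules go for each partner molecule. This reckoning counts partner as its charge less half of the substrate lost, an estimate that sets aside the partner spent while target climbed. On that count, in fractions of the charge, substrate left over substrate left plus 1.20 decays exponentially at 0.648 /min. The climb delays this clock by about 0.203 min.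

So dawn keeps 44.7% of its substrate against 37.3% in side product A, and the leader at dawn is substrate. Dusk keeps 19.8% of its substrate, and its leader is side product A at 64.8%. Midnight keeps 4.85% of its substrate, and its leader is side product A at 81.5%.

The forecast names substrate at 45% for dawn, side product A at 60% for dusk and side product A at 74% for midnight, lower than this reckoning at midnight, on the ground that target “eats substrate, with side product A counted double”.

The flasks give substrate at 45.9% for dawn, side product A at 60.9% for dusk and side product A at 77.5% for midnight. At dusk the plateau on the partner left, 58% of its charge, comes to 13.9% of the substrate charge, and target reads 14.9%.

The neighbouring flask holds the charges of dawn except for 0.40 mM of substrate, and it is read at the same 1.0 min. Its plateau, on the 84% of partner left, comes to 50.8% of its substrate charge, and the climb there takes about 1.02 min. This neighbour reads target 27.7%, still under that plateau, and side product A 22.8%, against 37.0% at dawn.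

The constants belong to no real substance; the flask was simulated.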